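**Retrosynthetic overview**
- The target, 2,5-dimethoxy-3-(indol-3-yl)-6-(7-prenylindol-3-yl)-1,4-benzoquinone, comes from its bis-N-Boc quinone, which comes from the matching hydroquinone by oxidation. The quinone ring is the only ring built; both indole nuclei are bought.
- Feature used: in the quinone ring the run C=O, C(7-prenylindol-3-yl), C(OMe), C=O is the four-carbon ring of a 3-aryl-4-methoxycyclobutene-1,2-dione, and the remaining C(indol-3-yl)=C(OMe) pair is a 1-aryl-2-methoxyvinyl group.
- Key disconnection: the ring bond between the carbonyl carbon next to the prenylindolyl carbon and its methoxy-bearing neighbour. It is made by thermal ring expansion (4π opening, 6π closure) of a 4-hydroxy-4-(1-aryl-2-methoxyvinyl)cyclobutenone.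
- The carbinol comes from a β-methoxyvinyllithium (N-Boc-indole-3-carbaldehyde; Wittig, bromination–dehydrobromination, Br/Li exchange) and an N-Boc indolyl methoxycyclobutenedione (squaric acid via squaryl dichloride, plus 7-prenylindole from 7-bromoindole).

Key step: step 9

Remark: the enol ether of the key-step precursor is handled and drawn as the Z isomer (OMe cis to the four-membered-ring carbon, trans to the indole), since this is what the vinyllithium with lithium syn to methoxy delivers with retention and the geometry vanishes on aromatisation; tert-butyl 3-formylindole-1-carboxylate is taken as a purchasable aldehyde.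

**Step 1**
Reactants: 1 squaric acid
Product: 2 squaryl dichloride (3,4-dichlorocyclobut-3-ene-1,2-dione)
Conditions: (COCl)2, DMF (cat.), CH2Cl2, reflux
Reagents that add atoms: oxalyl chloride, ClC(=O)C(=O)Cl
Why: Vilsmeier-type chlorodehydroxylation of the vinylogous diacid with oxalyl chloride/DMF is the standard preparation of squaryl dichloride.

**Step 2**
Reactants: 3 7-bromo-1H-indole
Product: 5 7-(3-methylbut-2-en-1-yl)-1H-indole (7-prenylindole), via 1-potassio-7-lithioindole 4 (not isolated)
Conditions: KH, THF, 0 °C; t-BuLi (2 equiv), −78 °C; prenyl bromide, −78 °C → rt; aq. NH4Cl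
Reagents that add atoms: prenyl bromide (1-bromo-3-methylbut-2-ene), CC(C)=CCBr
Why: KH masks N–H as the potassium salt so that t-BuLi effects clean bromine–lithium exchange at C7, and the aryllithium is alkylated by prenyl bromide at its unhindered primary carbon (SN2) to give the linear prenyl group.

**Step 3**
Reactants: 5 7-prenylindole; 2 squaryl dichloride
Product: 6 3-chloro-4-(7-prenyl-1H-indol-3-yl)cyclobut-3-ene-1,2-dione
Conditions: Et2O, 0 °C → rt, N2 sweep; filtration of the precipitate
Reagents that add atoms: none
Why: Squaryl dichloride is a vinylogous oxalyl chloride and should substitute the free indole at C3 without a Lewis acid (Friedel–Crafts-type addition–elimination), the mono-adduct precipitating from ether before the second chloride can be displaced.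

**Step 4**
Reactants: 6 3-chloro-4-(7-prenyl-1H-indol-3-yl)cyclobut-3-ene-1,2-dione
Product: 7 3-methoxy-4-(7-prenyl-1H-indol-3-yl)cyclobut-3-ene-1,2-dione
Conditions: MeOH, NaHCO3, CH2Cl2, 0 °C → rt
Reagents that add atoms: methanol, CO
Why: The remaining vinylogous acid chloride undergoes addition–elimination with methanol to the vinylogous methyl ester, NaHCO3 taking up the HCl so that the prenyl alkene is not exposed to acid.

**Step 5**
Reactants: 7 3-methoxy-4-(7-prenyl-1H-indol-3-yl)cyclobut-3-ene-1,2-dione
Product: 8 tert-butyl 3-(2-methoxy-3,4-dioxocyclobut-1-en-1-yl)-7-prenylindole-1-carboxylate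
Conditions: Boc2O, DMAP (cat.), MeCN, rt
Reagents that add atoms: di-tert-butyl dicarbonate, CC(C)(C)OC(=O)OC(=O)OC(C)(C)C
Why: The N–H, acidified by the 3-acyl-type substituent, is acylated by Boc2O under DMAP catalysis; the carbamate removes the acidic proton and damps indole donation into the carbonyl that must be attacked in step 8.

**Step 6**
Reactants: 9 tert-butyl 3-formylindole-1-carboxylate; 10 (methoxymethyl)triphenylphosphonium chloride
Product: 11 tert-butyl 3-(2-methoxyvinyl)indole-1-carboxylate (E/Z mixture)
Conditions: 10, NaN(SiMe3)2, THF, 0 °C; then 9, −78 → 0 °C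
Reagents that add atoms: none
Why: Wittig olefination of the aryl aldehyde with the preformed non-stabilised methoxymethylene ylide gives the enol ether as an E/Z mixture, which is acceptable because both isomers converge in step 7.

**Step 7**
Reactants: 11 tert-butyl 3-(2-methoxyvinyl)indole-1-carboxylate
Product: 13 tert-butyl 3-[(Z)-1-bromo-2-methoxyvinyl]indole-1-carboxylate, via 1,2-dibromo-2-methoxyethyl adduct 12 (not isolated)
Conditions: Br2, CH2Cl2, −78 °C; then iPr2NEt, −78 °C → rt; chromatography on Et3N-treated silica
Reagents that add atoms: bromine, BrBr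
Why: Br2 adds to the enol ether much faster than to the carbamate-deactivated indole, the α-bromo ether ionises to an oxocarbenium ion from which the amine removes the benzylic proton (bromination–dehydrobromination as used for 2-bromovinyl ethers and 5-bromo-3,4-dihydro-2H-pyran), and the isomer with Br cis to OMe and the indole trans is expected to predominate and is the one carried on.

**Step 8**
Reactants: 13 tert-butyl 3-[(Z)-1-bromo-2-methoxyvinyl]indole-1-carboxylate; 8 tert-butyl 3-(2-methoxy-3,4-dioxocyclobut-1-en-1-yl)-7-prenylindole-1-carboxylate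
Product: 15 racemic 4-hydroxy-3-methoxy-4-[(Z)-2-methoxy-1-(1-Boc-indol-3-yl)vinyl]-2-(1-Boc-7-prenylindol-3-yl)cyclobut-2-en-1-one, via syn-methoxy vinyllithium 14 (not isolated)
Conditions: 13, t-BuLi (2 equiv), THF, −78 °C; then 8, THF, −78 °C; aq. NH4Cl at −78 °C
Reagents that add atoms: none
Why: Bromine–lithium exchange proceeds with retention to a vinyllithium whose lithium is syn to OMe (internally coordinated and slow to lose LiOMe), which adds 1,2 to the more electrophilic carbonyl of 8, the one next to the OMe-bearing carbon and outside the vinylogous ester, as is general for organolithium additions to 3-alkoxy-4-arylcyclobutenediones; the carbinol stereocentre forms racemic and is destroyed in step 9.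

**Step 9**
Reactants: 15 racemic 4-hydroxy-3-methoxy-4-[(Z)-2-methoxy-1-(1-Boc-indol-3-yl)vinyl]-2-(1-Boc-7-prenylindol-3-yl)cyclobut-2-en-1-one
Product: 18 2,5-dimethoxy-3-(1-Boc-indol-3-yl)-6-(1-Boc-7-prenylindol-3-yl)benzene-1,4-diol, via dienylketene 16 (not isolated), via cyclohexadienone tautomer 17 (not isolated)
Conditions: PhMe (degassed, dilute), 110 °C
Reagents that add atoms: none
Why: Heating cleaves the C1–C4 bond of the cyclobutenone by conrotatory 4π electrocyclic opening to dienylketene 16, whose ketene carbon then bonds to the methoxy-bearing vinyl terminus in a thermal disrotatory 6π electrocyclisation to cyclohexadienone 17, and enolisation of its CH(OMe) centre gives the aromatic hydroquinone 18. The closest known reaction type is the Moore rearrangement of 4-alkenyl-4-hydroxycyclobutenones, made from 3-alkoxy-4-arylcyclobutenediones, to hydroquinones in hot toluene or xylene. The one ring formed, the six-membered carbocycle, closes by 6π electrocyclisation with the new bond between the former carbonyl carbon C1 and the vinyl CH(OMe) carbon. No stereocentre is created in 18: the only sp3 centre on the pathway, CH(OMe) of 17, is racemic and is erased by tautomerisation, and the carbinol carbon of 15 becomes a ring C–OH carbon. The step needs torquoselectivity that turns the alkenyl group inward toward the ketene, which the carbinol OH secures because this strong donor rotates outward; the para placement of the two OMe groups and of the two indoles is already fixed by the connectivity of 15. The vinyl OMe points inward in 16, which should be tolerated because the partner terminus is an unhindered sp ketene carbon.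

**Step 10**
Reactants: 18 2,5-dimethoxy-3-(1-Boc-indol-3-yl)-6-(1-Boc-7-prenylindol-3-yl)benzene-1,4-diol (used crude)
Product: 19 2,5-dimethoxy-3-(1-Boc-indol-3-yl)-6-(1-Boc-7-prenylindol-3-yl)-1,4-benzoquinone
Conditions: Ag2O, Na2SO4, Et2O, rt
Reagents that add atoms: none
Why: Electron-rich hydroquinones are dehydrogenated to quinones by Ag2O under neutral conditions that leave the Boc groups, the methoxy groups and the prenyl alkene untouched.

**Step 11**
Reactants: 19 2,5-dimethoxy-3-(1-Boc-indol-3-yl)-6-(1-Boc-7-prenylindol-3-yl)-1,4-benzoquinone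
Product: 20 2,5-dimethoxy-3-(1H-indol-3-yl)-6-(7-prenyl-1H-indol-3-yl)-1,4-benzoquinone (target)
Conditions: NaOMe (cat.), dry MeOH/THF, 0 °C → rt; aq. NH4Cl
Reagents that add atoms: none
Why: N-Boc groups on indoles bearing an electron-poor quinonyl substituent are cleaved by catalytic methoxide through acyl transfer to methanol, methoxide attack at the methoxy-bearing quinone carbons is degenerate, and the prenyl group, which could cyclise onto the free indole under acid, never meets acid.

**Compound list**
1 | squaric acid (3,4-dihydroxycyclobut-3-ene-1,2-dione) | OC1=C(O)C(=O)C1=O | starting material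
2 | squaryl dichloride (3,4-dichlorocyclobut-3-ene-1,2-dione) | ClC1=C(Cl)C(=O)C1=O | intermediate
3 | 7-bromo-1H-indole | Brc1cccc2cc[nH]c12 | starting material
4 | 1-potassio-7-lithioindole | [Li]c1cccc2ccn([K])c12 | intermediate (not isolated)
5 | 7-(3-methylbut-2-en-1-yl)-1H-indole (7-prenylindole) | CC(C)=CCc1cccc2cc[nH]c12 | intermediate
6 | 3-chloro-4-(7-prenyl-1H-indol-3-yl)cyclobut-3-ene-1,2-dione | ClC1=C(c2c[nH]c3c(CC=C(C)C)cccc23)C(=O)C1=O | intermediate
7 | 3-methoxy-4-(7-prenyl-1H-indol-3-yl)cyclobut-3-ene-1,2-dione | COC1=C(c2c[nH]c3c(CC=C(C)C)cccc23)C(=O)C1=O | intermediate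
8 | tert-butyl 3-(2-methoxy-3,4-dioxocyclobut-1-en-1-yl)-7-prenylindole-1-carboxylate | COC1=C(c2cn(C(=O)OC(C)(C)C)c3c(CC=C(C)C)cccc23)C(=O)C1=O | intermediate
9 | tert-butyl 3-formylindole-1-carboxylate | O=Cc1cn(C(=O)OC(C)(C)C)c2ccccc12 | starting material
10 | (methoxymethyl)triphenylphosphonium chloride | COC[P+](c1ccccc1)(c1ccccc1)c1ccccc1.[Cl-] | starting material
11 | tert-butyl 3-(2-methoxyvinyl)indole-1-carboxylate, E/Z mixture | COC=Cc1cn(C(=O)OC(C)(C)C)c2ccccc12 | intermediate
12 | tert-butyl 3-(1,2-dibromo-2-methoxyethyl)indole-1-carboxylate, diastereomer mixture | COC(Br)C(Br)c1cn(C(=O)OC(C)(C)C)c2ccccc12 | intermediate (not isolated)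
13 | tert-butyl 3-[(Z)-1-bromo-2-methoxyvinyl]indole-1-carboxylate (Br cis to OMe) | CO/C=C(\Br)c1cn(C(=O)OC(C)(C)C)c2ccccc12 | intermediate
14 | [(E)-2-methoxy-1-(1-Boc-indol-3-yl)vinyl]lithium (Li cis to OMe) | CO/C=C(\[Li])c1cn(C(=O)OC(C)(C)C)c2ccccc12 | intermediate (not isolated)
15 | racemic 4-hydroxy-3-methoxy-4-[(Z)-2-methoxy-1-(1-Boc-indol-3-yl)vinyl]-2-(1-Boc-7-prenylindol-3-yl)cyclobut-2-en-1-one | CO/C=C(\C1(O)C(OC)=C(c2cn(C(=O)OC(C)(C)C)c3c(CC=C(C)C)cccc23)C1=O)c1cn(C(=O)OC(C)(C)C)c2ccccc12 | intermediate
16 | dienylketene (3Z,5Z)-4-hydroxy-3,6-dimethoxy-5-(1-Boc-indol-3-yl)-2-(1-Boc-7-prenylindol-3-yl)hexa-1,3,5-trien-1-one | O=C=C(c1cn(C(=O)OC(C)(C)C)c2c(CC=C(C)C)cccc12)/C(OC)=C(/O)C(=C\OC)/c1cn(C(=O)OC(C)(C)C)c2ccccc12 | intermediate (not isolated)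
17 | racemic 4-hydroxy-3,6-dimethoxy-5-(1-Boc-indol-3-yl)-2-(1-Boc-7-prenylindol-3-yl)cyclohexa-2,4-dien-1-one | COC1C(=O)C(c2cn(C(=O)OC(C)(C)C)c3c(CC=C(C)C)cccc23)=C(OC)C(O)=C1c1cn(C(=O)OC(C)(C)C)c2ccccc12 | intermediate (not isolated)
18 | 2,5-dimethoxy-3-(1-Boc-indol-3-yl)-6-(1-Boc-7-prenylindol-3-yl)benzene-1,4-diol | COc1c(O)c(-c2cn(C(=O)OC(C)(C)C)c3c(CC=C(C)C)cccc23)c(OC)c(O)c1-c1cn(C(=O)OC(C)(C)C)c2ccccc12 | intermediate
19 | 2,5-dimethoxy-3-(1-Boc-indol-3-yl)-6-(1-Boc-7-prenylindol-3-yl)-1,4-benzoquinone | COC1=C(c2cn(C(=O)OC(C)(C)C)c3ccccc23)C(=O)C(OC)=C(c2cn(C(=O)OC(C)(C)C)c3c(CC=C(C)C)cccc23)C1=O | intermediate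
20 | 2,5-dimethoxy-3-(1H-indol-3-yl)-6-(7-prenyl-1H-indol-3-yl)-1,4-benzoquinone | COC1=C(c2c[nH]c3ccccc23)C(=O)C(OC)=C(c2c[nH]c3c(CC=C(C)C)cccc23)C1=O | target

**Step count**
Total step count: 11. Longest linear sequence: 8 steps (3 → 5 → 6 → 7 → 8 → 15 → 18 → 19 → 20; the branch from 1 is equally long, the branch from 9 shorter).

**Steps most likely to fail**

Step 9, the key step. The closure of 16 may be slowed by the inward methoxy group, giving the ketene time to be captured by oxygen nucleophiles or to polymerise. Cyclohexadienone 17 may also lose methanol instead of enolising, which would give a quinone lacking one methoxy group, and prolonged heating may strip the carbamates or degrade the enol ether. The fallback abandons the ring expansion and takes the six-membered ring from a preformed quinone by known chemistry, setting out from 5. Acid-promoted conjugate addition of indole to 2,5-dichloro-1,4-benzoquinone (HCl, THF) would give 2,5-dichloro-3-(1H-indol-3-yl)benzene-1,4-diol F1, which DDQ would oxidise to 2,5-dichloro-3-(1H-indol-3-yl)-1,4-benzoquinone F2. Compound 5 would then add to the one free position of F2 in AcOH, conditions mild enough for the prenyl group, to give 2,5-dichloro-3-(1H-indol-3-yl)-6-(7-prenyl-1H-indol-3-yl)benzene-1,4-diol F3, and DDQ would give 2,5-dichloro-3-(1H-indol-3-yl)-6-(7-prenyl-1H-indol-3-yl)-1,4-benzoquinone F4. NaOMe in dry MeOH would replace both chlorides by addition–elimination, and the fallback comes back to the route at the target 20.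

Step 8. The vinyllithium may lose lithium methoxide by β-elimination (giving the 3-ethynylindole) if the temperature rises or if any isomer with lithium anti to methoxy is present. t-BuLi or the vinyllithium may instead abstract the indole C2 proton or attack a carbamate, and part of the addition may go to the vinylogous ester carbonyl. The fallback replaces the organolithium by an alkenylmagnesium reagent made without t-BuLi, setting out from 11. ICl (CH2Cl2, −78 °C) would give tert-butyl 3-(2-chloro-1-iodo-2-methoxyethyl)indole-1-carboxylate F5, from which iPr2NEt would remove HCl to give tert-butyl 3-[(Z)-1-iodo-2-methoxyvinyl]indole-1-carboxylate F6. Iodine–magnesium exchange with iPrMgCl·LiCl (THF, −40 °C), which tolerates carbamates and gives a far less basic and less elimination-prone carbanion, would give [(Z)-2-methoxy-1-(1-Boc-indol-3-yl)vinyl]magnesium chloride F7. Its addition to the ketone-like carbonyl of 8 comes back to the route at 15.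

Step 7. HBr may be lost in the wrong sense, the wrong double-bond isomer (Br anti to OMe, whose lithio derivative cannot be used) may form, or the labile indolylmethyl bromide in 12 may ionise and decompose before elimination. The fallback separates halogenation from alkene formation through a stable acetal, setting out from 11. NBS in MeOH (−20 °C, bromo-methoxylation of the enol ether) would give tert-butyl 3-(1-bromo-2,2-dimethoxyethyl)indole-1-carboxylate F8, which can be purified. Me3SiOTf with iPr2NEt (CH2Cl2, −20 °C), the standard conversion of dimethyl acetals into methyl enol ethers by loss of methanol, would then form the bromo enol ether under conditions in which the geometry can equilibrate through the oxocarbenium ion, coming back to the route at 13.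

Further compounds
F1 | step 9 | 2,5-dichloro-3-(1H-indol-3-yl)benzene-1,4-diol | Oc1cc(Cl)c(O)c(-c2c[nH]c3ccccc23)c1Cl
F2 | step 9 | 2,5-dichloro-3-(1H-indol-3-yl)-1,4-benzoquinone | O=C1C=C(Cl)C(=O)C(c2c[nH]c3ccccc23)=C1Cl
F3 | step 9 | 2,5-dichloro-3-(1H-indol-3-yl)-6-(7-prenyl-1H-indol-3-yl)benzene-1,4-diol | Oc1c(Cl)c(-c2c[nH]c3ccccc23)c(O)c(Cl)c1-c1c[nH]c2c(CC=C(C)C)cccc12
F4 | step 9 | 2,5-dichloro-3-(1H-indol-3-yl)-6-(7-prenyl-1H-indol-3-yl)-1,4-benzoquinone | O=C1C(Cl)=C(c2c[nH]c3ccccc23)C(=O)C(Cl)=C1c1c[nH]c2c(CC=C(C)C)cccc12
F5 | step 8 | tert-butyl 3-(2-chloro-1-iodo-2-methoxyethyl)indole-1-carboxylate | COC(Cl)C(I)c1cn(C(=O)OC(C)(C)C)c2ccccc12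
F6 | step 8 | tert-butyl 3-[(Z)-1-iodo-2-methoxyvinyl]indole-1-carboxylate | CO/C=C(\I)c1cn(C(=O)OC(C)(C)C)c2ccccc12
F7 | step 8 | [(Z)-2-methoxy-1-(1-Boc-indol-3-yl)vinyl]magnesium chloride | CO/C=C(\[Mg]Cl)c1cn(C(=O)OC(C)(C)C)c2ccccc12
F8 | step 7 | tert-butyl 3-(1-bromo-2,2-dimethoxyethyl)indole-1-carboxylate | COC(OC)C(Br)c1cn(C(=O)OC(C)(C)C)c2ccccc12
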